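All runs were generated by integration with made-up constants; the scatter is artificial.

Per equivalent of incoming ligand, the alder run held more complex with two exchanged at 8.00 h than the oak run, as read: 3.53% against 3.18%.

| setting | oak | alder | violet | ochre | teal |
|---|---|---|---|---|---|
| starting complex | 0.050 M | 0.050 M | 0.050 M | 0.050 M | 0.050 M |
| incoming ligand | 1.1 equiv | 3.6 equiv | 0.800 equiv | 1.50 equiv | 3.00 equiv |
| remark | run made earlier | run made earlier |  |  |  |
| time |  |  | 10 h | 10 h | 10 h |

| run | time / h | complex with two exchanged / % | complex with one exchanged / % |
|---|---|---|---|
| oak | 0.500 | 2.7 | 6.0 |
| oak | 1.33 | 4.1 | 6.0 |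
| oak | 3.00 | 4.2 | 4.7 |
| oak | 8.00 | 3.5 | 3.7 |
| alder | 2.00 | 15.5 | 11.5 |
| alder | 4.00 | 14.8 | 9.3 |
| alder | 5.00 | 13.6 | 8.9 |
| alder | 8.00 | 12.7 | 6.7 |

(standard deviation of a reading: 0.3 percentage points)

- percentages count the starting complex that a species holds: one self-condensation product or side product B counts as two
- what may be going on: starting complex + incoming ligand <-> leaving ligand + complex with one exchanged; complex with one exchanged + incoming ligand <-> leaving ligand + complex with two exchanged; leaving ligand + starting complex -> side product A; 2 starting complex -> self-condensation product; starting complex + complex with one exchanged -> side product B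

- how much complex with two exchanged is there at the end, in percent of the starting complex charged: for each flask in turn (violet, ochre, teal)

We reckon with the yield per equivalent, y: percent of complex with two exchanged at 10 h divided by the equivalents charged. For a first pass, the alder figure above is a ceiling on y, since the complex with two exchanged is fading in both runs. We then go round once more and fade each run's last reading over the remaining hours. Alder's late readings give a slowest fade of 0.0228 h⁻¹ and a faster one of 0.0383 h⁻¹. Alder with the slow fade gives the ceiling on yield per equivalent, 3.37%. Oak with the fast fade gives the floor, 2.95%.

Ochre and teal lie between oak and alder in charge, so our brackets are 4.42% to 5.06% for ochre and 8.84% to 10.1% for teal. Violet lies below oak in charge, and y rose from oak to alder as read, so we take oak with the slow fade, 3.04%, as the top of violet's y; that sets violet a ceiling of 2.43% and no floor.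

The forecast gives 2.2%, 4.6% and 9.7%, saying “the yield is nearly proportional to equivalents”. Each value stands inside our limits.

The flasks give 1.94%, 4.59% and 9.93%.

    starting complex + incoming ligand ⇌ leaving ligand + complex with one exchanged (K = 0.830, k = 0.150 M⁻¹ min⁻¹)
    complex with one exchanged + incoming ligand ⇌ leaving ligand + complex with two exchanged (K = 0.240, k = 0.330 M⁻¹ min⁻¹)
    leaving ligand + starting complex → side product A (k = 0.450 M⁻¹ min⁻¹)
    2 starting complex → self-condensation product (k = 4.40 × 10⁻⁴ M⁻¹ min⁻¹)
    starting complex + complex with one exchanged → side product B (k = 1.90 M⁻¹ min⁻¹)

Ochre's y is 3.06% and teal's 3.31%, both under the ceiling of 3.37%. For the forecast to fail, y would have to bend further from proportion, and violet, at 2.42%, already lies below the floor. In violet at 0.774 h, complex with one exchanged was going into side product B 5.9 times as fast as it was going forward to complex with two exchanged, counting the forward rate of that reversible step by itself. By 10.0 h, violet held 67.5% of its starting complex as side product B.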